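The earlier runs and the new flask stem from a simulated flask from invented constants, noise included.

The time of reading can matter to the share of target in target plus side product: target might, for instance, later feed side product. If the two form side by side in a constant ratio, time drops out, so we check the readings first.

| setting | alpha | flask |
|---|---|---|
| substrate | 0.020 M | 0.020 M |
| remark | the very flask that is asked about, followed so far |  |
| time |  | 25 min |

alpha run (percent of the substrate charged)

| time / min | target / % | side product / % |
|---|---|---|
| 0.667 | 8 | 2 |
| 1.33 | 13 | 1 |
| 2.00 | 19 | 0 |
| 3.00 | 28 | 1 |
| 4.00 | 29 | 2 |
| 5.00 | 41 | 3 |

(each reading ± 2 percentage points)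



1. share of target in target plus side product at 20 s
2. share of target in target plus side product at 3.0 min
3. share of target in target plus side product at 25 min

Up to 2.00 min, the alpha run gives a share of 93.0%, and after it 94.2%. That shows no fall, though both carry wide scatter. We therefore take the share as constant, and carry it past the last reading at 5.00 min on that choice.

The charge asks for no care, since both products are counted in percent of it and the alpha run is this very flask. The readings matter unequally. Summed, target gives 138% and side product 9.00%. One side-product reading off by 2 percentage points moves the share by 1.3 points, but one target reading off by as much moves it by 0.082 points, so the small side-product readings weigh far more.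

Our number is the branching share, a selectivity: target's part of both products, summed over the run, 93.9%. The scatter of the side-product sum puts it between 90.8% and 97.1%, and we commit to it at all three times.

The forecast differs at the end. It gives 96%, 95% and 85%, saying: “I lean towards a high share but keep a wide range reaching down to the consecutive case”.

The flask gives 95.6%, 95.6% and 95.8%.

    intermediate B ⇌ intermediate C (K = 0.890, k = 8.70 × 10⁻⁵ s⁻¹)
    substrate ⇌ intermediate A (K = 0.290, k = 0.0370 s⁻¹)
    intermediate A → intermediate B (k = 0.00130 s⁻¹)
    intermediate A → side product (k = 4.00 × 10⁻⁴ s⁻¹)
    intermediate A → target (k = 0.00870 s⁻¹)
    intermediate B ⇌ intermediate D (K = 48.0, k = 0.00200 s⁻¹)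
    intermediate B → target (k = 8.30 × 10⁻⁴ s⁻¹)

In this flask, the rate constant of intermediate A to target is 21.8 times that of intermediate A to side product. Our share lies 1.9 points below the value at 25 min, and the forecast lies 11 points below it. A neighbour flask charged with 0.0080 M holds 83.9% of target at 25.0 min. Our share turns that into 5.45% of side product, and the neighbour flask holds 3.71%.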